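**Assumption:** the SMILES is taken literally: cis ring fusion with H‑1, H‑4a and H‑11a all syn (1R,4aS,11aS), 9S,10S (trans), 12S,13R (anti), 7E (xenicane numbering). Genipin is treated as an inexpensive commercial chiral‑pool compound.

## Retrosynthetic overview

1. 26 ⇒ ynal 25: the last bond is C10–C11, closing the nine‑membered ring by a Ni‑catalysed electroreductive exo‑selective alkyne–aldehyde macrocyclization (gives C11=CH2 and C10–OH).
2. 25 ⇒ alkyl iodide 17 + (E)‑vinyl iodide 23 (C6–C7, Negishi); 23 comes from (R)‑glyceraldehyde acetonide, which supplies C9.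
3. 17 ⇒ vinyl iodide 10 + aldehyde 15 (C4–C12, Nozaki–Hiyama–Kishi); 15 comes from (S)‑glyceraldehyde acetonide, which supplies C13 and controls C12.
4. 10 ⇒ genipin 1: the cis‑fused dihydropyran (C4a, C11a) is bought; the cyclopentene is opened by enal epoxidation and Eschenmoser–Tanabe fragmentation (C11 alkyne + C6 aldehyde), CO2Me is removed by iododecarboxylation, and C1–OAc is set by anomeric Mitsunobu inversion.
5. Ring order: the dihydropyran is present from genipin throughout; the cyclononene is formed last.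

## Route

**Step 1**
Reactants: 1, genipin
Product: 2, 10‑oxogenipin (methyl (1R,4aS,7aS)‑7‑formyl‑1‑hydroxy‑1,4a,5,7a‑tetrahydrocyclopenta[c]pyran‑4‑carboxylate)
Conditions: activated MnO2, CH2Cl2, rt
Reagents that add atoms: none
Why: MnO2 allylic oxidation converts only the primary allylic alcohol to the enal; the non‑allylic lactol OH is left alone.

**Step 2**
Reactants: 2, 10‑oxogenipin
Product: 3, methyl (1S,4aS,7aS)‑1‑(tert‑butyldimethylsilyloxy)‑7‑formyl‑1,4a,5,7a‑tetrahydrocyclopenta[c]pyran‑4‑carboxylate (same C1 geometry as genipin; the descriptor changes only because OSi outranks the ring O)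
Conditions: TBSCl, imidazole, DMF, 0 °C → rt
Reagents that add atoms: TBSCl, CC(C)(C)[Si](C)(C)Cl
Why: Lactol silylation masks the hemiacetal for the hydride and hydroxide steps; no bond at C1 is broken, so the genipin anomeric configuration is kept.

**Step 3**
Reactants: 3
Product: 4, the 6,7‑epoxide of 3 (iridoid C7–C8 oxirane on the convex face, cis to H‑4a/H‑7a; epoxy aldehyde)
Conditions: 30% H2O2, NaHCO3, MeOH–THF, 0 °C
Reagents that add atoms: hydrogen peroxide, OO
Why: Weitz–Scheffer nucleophilic epoxidation of the enal from the convex face; the push–pull β‑alkoxyacrylate is not an acceptor, and the two new stereocentres are destroyed in step 4.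

**Step 4**
Reactants: 4
Product: 5, methyl (2S,3S,4S)‑2‑(tert‑butyldimethylsilyloxy)‑3‑ethynyl‑4‑(2‑hydroxyethyl)‑3,4‑dihydro‑2H‑pyran‑5‑carboxylate (ethynyl and hydroxyethyl cis)
Conditions: TsNHNH2, CH2Cl2/AcOH (2:1), −20 °C → rt; then NaBH4, 0 °C
Reagents that add atoms: none
Why: Eschenmoser–Tanabe fragmentation of the epoxy‑aldehyde tosylhydrazone cleaves the former C=C bond to a terminal alkyne and an aldehyde, which NaBH(OAc)3 formed in situ reduces in the same pot; the cis ring substituents are the untouched genipin ring fusion.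

**Step 5**
Reactants: 5
Product: 6, (2S,3S,4S)‑2‑(tert‑butyldimethylsilyloxy)‑3‑ethynyl‑4‑(2‑hydroxyethyl)‑3,4‑dihydro‑2H‑pyran‑5‑carboxylic acid
Conditions: LiOH·H2O, THF/MeOH/H2O, 40 °C; pH 5 work‑up
Reagents that add atoms: lithium hydroxide, [Li+].[OH-]
Why: Saponification of the vinylogous carbonate methyl ester; silyl acetal, alkyne and enol ether tolerate aqueous hydroxide.

**Step 6**
Reactants: 6
Product: 7, 2‑[(2S,3S,4S)‑2‑(tert‑butyldimethylsilyloxy)‑3‑ethynyl‑5‑iodo‑3,4‑dihydro‑2H‑pyran‑4‑yl]ethan‑1‑ol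
Conditions: NIS, NaHCO3, MeCN, 0 °C, dark
Reagents that add atoms: N‑iodosuccinimide, O=C1CCC(=O)N1I
Why: Hunsdiecker‑type iododecarboxylation: the enol ether is iodinated ipso to CO2H and the oxocarbenium loses CO2 to return the enol ether as the vinyl iodide; the terminal alkyne is inert to NIS without Ag(I) or strong base.

**Step 7**
Reactants: 7
Product: 8, tert‑butyl{[(2S,3S,4S)‑3‑ethynyl‑5‑iodo‑4‑(2‑iodoethyl)‑3,4‑dihydro‑2H‑pyran‑2‑yl]oxy}dimethylsilane
Conditions: PPh3, I2, imidazole, CH2Cl2, 0 °C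
Reagents that add atoms: iodine, II
Why: Appel iodination of the primary alcohol.

**Step 8**
Reactants: 8
Product: 9, (2R,3S,4S)‑3‑ethynyl‑5‑iodo‑4‑(2‑iodoethyl)‑3,4‑dihydro‑2H‑pyran‑2‑ol (lactol, OH trans to ethynyl as in genipin)
Conditions: TBAF/AcOH (1:1), THF, 0 °C; used directly
Reagents that add atoms: none
Why: Buffered fluoride desilylation; the buffer prevents ring‑opening and epimerisation, and the lactol is expected to rest as the genipin‑type anomer (OH trans to the neighbouring substituent).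

**Step 9**
Reactants: 9
Product: 10, (2R,3S,4S)‑3‑ethynyl‑5‑iodo‑4‑(2‑iodoethyl)‑3,4‑dihydro‑2H‑pyran‑2‑yl acetate (OAc cis to ethynyl)
Conditions: PPh3, DIAD, AcOH, toluene/THF, −20 → 0 °C
Reagents that add atoms: acetic acid, CC(=O)O
Why: Anomeric Mitsunobu esterification: SN2 displacement of the oxyphosphonium by acetate inverts C2, giving the target's C1 configuration under control of the adjacent bought stereocentre.

**Step 10**
Reactants: 11, (S)‑2,2‑dimethyl‑1,3‑dioxolane‑4‑carbaldehyde ((S)‑glyceraldehyde acetonide)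
Product: 12, (R)‑2,2‑dimethyl‑4‑(2‑methylprop‑1‑en‑1‑yl)‑1,3‑dioxolane
Conditions: i‑PrPPh3I, n‑BuLi, THF, −78 °C → rt
Reagents that add atoms: isopropyltriphenylphosphonium iodide, CC(C)[P+](c1ccccc1)(c1ccccc1)c1ccccc1.[I-]
Why: Wittig olefination with the isopropylidene ylide; no E/Z issue and the α‑stereocentre (future C13) is retained at low temperature.

**Step 11**
Reactants: 12
Product: 13, (R)‑4‑methylpent‑3‑ene‑1,2‑diol
Conditions: 80% aq. AcOH, rt
Reagents that add atoms: none
Why: Mild acetonide hydrolysis; weak acid avoids ionising the allylic alcohol.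

**Step 12**
Reactants: 13
Product: 14, (R)‑4‑methyl‑1‑(triethylsilyloxy)pent‑3‑en‑2‑yl benzoate
Conditions: TESCl, imidazole, CH2Cl2, −78 °C; then BzCl, pyridine, DMAP, 0 °C
Reagents that add atoms: TESCl, CC[Si](Cl)(CC)CC; benzoyl chloride, O=C(Cl)c1ccccc1
Why: Primary‑selective silylation followed by benzoylation of the secondary alcohol in one pot.

**Step 13**
Reactants: 14
Product: 15, (R)‑2‑(benzoyloxy)‑4‑methylpent‑3‑enal
Conditions: (COCl)2, DMSO, CH2Cl2, −78 → −40 °C; i‑Pr2NEt, −78 °C; used crude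
Reagents that add atoms: none
Why: Swern conditions oxidise a primary TES ether directly to the aldehyde; Hünig's base at low temperature avoids epimerisation or conjugation.

**Step 14**
Reactants: 10 and 15
Product: 16, (1S,2R)‑1‑[(2R,3S,4S)‑2‑acetoxy‑3‑ethynyl‑4‑(2‑iodoethyl)‑3,4‑dihydro‑2H‑pyran‑5‑yl]‑1‑hydroxy‑4‑methylpent‑3‑en‑2‑yl benzoate
Conditions: CrCl2 (5 equiv), NiCl2 (2 mol %), DMSO/THF, rt
Reagents that add atoms: none
Why: Nozaki–Hiyama–Kishi coupling: Ni inserts only into the sp2 C–I bond, and the alkenyl‑Cr(III) adds to the non‑chelating α‑benzoyloxy aldehyde under polar Felkin–Anh control to give the 1,2‑anti (12S,13R) product, so C12 is set by the bought C13.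

**Step 15**
Reactants: 16
Product: 17, (1S,2R)‑1‑acetoxy‑1‑[(2R,3S,4S)‑2‑acetoxy‑3‑ethynyl‑4‑(2‑iodoethyl)‑3,4‑dihydro‑2H‑pyran‑5‑yl]‑4‑methylpent‑3‑en‑2‑yl benzoate
Conditions: Ac2O, pyridine, DMAP (cat.), CH2Cl2, 0 °C
Reagents that add atoms: acetic anhydride, CC(=O)OC(C)=O
Why: DMAP‑catalysed acetylation of the only free hydroxyl, done promptly to pre‑empt benzoate migration.

**Step 16**
Reactants: 18, (R)‑2,2‑dimethyl‑1,3‑dioxolane‑4‑carbaldehyde ((R)‑glyceraldehyde acetonide)
Product: 19, (S)‑4‑(2,2‑dibromovinyl)‑2,2‑dimethyl‑1,3‑dioxolane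
Conditions: CBr4, PPh3, Et3N, CH2Cl2, 0 °C
Reagents that add atoms: carbon tetrabromide, BrC(Br)(Br)Br
Why: Corey–Fuchs (Ramirez) dibromo‑olefination; the amine buffer protects the α‑stereocentre (future C9).

**Step 17**
Reactants: 19
Product: 20, (S)‑2,2‑dimethyl‑4‑(prop‑1‑yn‑1‑yl)‑1,3‑dioxolane
Conditions: n‑BuLi (2.1 equiv), THF, −78 °C; MeI, −78 °C → rt
Reagents that add atoms: iodomethane, CI
Why: Second stage of the Corey–Fuchs sequence; the lithium acetylide is methylated in situ.

**Step 18**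
Reactants: 20
Product: 21, (S,E)‑4‑(2‑iodoprop‑1‑en‑1‑yl)‑2,2‑dimethyl‑1,3‑dioxolane
Conditions: Cp2Zr(H)Cl (2 equiv), THF, 50 °C; then I2, 0 °C
Reagents that add atoms: iodine, II
Why: Hydrozirconation–iodination: syn addition with Zr on the less hindered methyl‑bearing carbon (after equilibration) and iodinolysis with retention give the (E)‑iodide with I trans to the stereocentre.

**Step 19**
Reactants: 21
Product: 22, (S,E)‑4‑iodopent‑3‑ene‑1,2‑diol
Conditions: PPTS, MeOH, 40 °C
Reagents that add atoms: none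
Why: Acetonide methanolysis; the vinyl iodide is inert.

**Step 20**
Reactants: 22
Product: 23, (S,E)‑4‑iodo‑1‑(triethylsilyloxy)pent‑3‑en‑2‑yl acetate
Conditions: TESCl, imidazole, CH2Cl2, −78 °C; then Ac2O, pyridine, DMAP, 0 °C
Reagents that add atoms: TESCl, CC[Si](Cl)(CC)CC; acetic anhydride, CC(=O)OC(C)=O
Why: Primary‑selective silylation then acetylation installs the C9 acetate before C10–OH exists.

**Step 21**
Reactants: 17 and 23
Product: 24, (S,E)‑6‑[(2R,3S,4S)‑2‑acetoxy‑5‑[(1S,2R)‑1‑acetoxy‑2‑(benzoyloxy)‑4‑methylpent‑3‑en‑1‑yl]‑3‑ethynyl‑3,4‑dihydro‑2H‑pyran‑4‑yl]‑4‑methyl‑1‑(triethylsilyloxy)hex‑3‑en‑2‑yl acetate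
Conditions: Zn dust, LiCl, THF, 30 °C (17 → alkylzinc iodide); then 23, Pd(OAc)2/SPhos (5 mol %), THF, rt
Reagents that add atoms: none
Why: Negishi sp3–sp2 coupling forms C6–C7 with retention of the E geometry; oxidative addition to the vinyl iodide is much faster than ionisation of the hindered secondary allylic esters.

**Step 22**
Reactants: 24
Product: 25, (S,E)‑6‑[(2R,3S,4S)‑2‑acetoxy‑5‑[(1S,2R)‑1‑acetoxy‑2‑(benzoyloxy)‑4‑methylpent‑3‑en‑1‑yl]‑3‑ethynyl‑3,4‑dihydro‑2H‑pyran‑4‑yl]‑4‑methyl‑1‑oxohex‑3‑en‑2‑yl acetate (ynal)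
Conditions: (COCl)2, DMSO, CH2Cl2, −78 → −40 °C; i‑Pr2NEt, −78 °C; used crude
Reagents that add atoms: none
Why: Direct Swern oxidation of the primary TES ether gives the α‑acetoxy aldehyde without a separate deprotection; cold amine base avoids C9 epimerisation.

**Step 23**
Reactants: 25
Product: 26, target
Conditions: (IPr)Ni(styrene)2 (10–15 mol %), HFIP (3 equiv), n‑Bu4NPF6, THF/DMA, RVC cathode / Zn anode, undivided cell, controlled potential at the Ni(II)/Ni(0) couple, 25 added by syringe pump to 2 mM, rt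
Reagents that add atoms: none
Why: Proposed new method: Ni(0)–IPr couples the terminal alkyne and the aldehyde by oxidative cyclization at the internal alkyne carbon (the bulky NHC favours the exo mode and the nine‑membered ring), HFIP protonates the Ni–O and Ni–C bonds and the cathode returns Ni(II) to Ni(0) in place of a silane, giving the C10–C11 bond, the exo‑methylene and free C10–OH; the 9,10‑trans (10S) alcohol is expected from a transition state with the Ni‑bound oxygen exo to the forming ring and C9–OAc pseudo‑equatorial, though acyclic Felkin–Anh preference would favour the cis epimer, so this is not certain; closest known reactions are Ni(0)/NHC/silane reductive ynal macrocyclization and Ni electroreductive couplings.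

## Compound list

1 | genipin | OCC=1[C@H]2[C@H](O)OC=C(C(=O)OC)[C@H]2CC=1 | starting material
2 | 10‑oxogenipin | O=CC=1[C@H]2[C@H](O)OC=C(C(=O)OC)[C@H]2CC=1 | intermediate
3 | 1‑O‑TBS‑10‑oxogenipin | O=CC=1[C@H]2[C@H](O[Si](C)(C)C(C)(C)C)OC=C(C(=O)OC)[C@H]2CC=1 | intermediate
4 | convex‑face epoxy aldehyde of 3 | O=C[C@@]13[C@H]2[C@H](O[Si](C)(C)C(C)(C)C)OC=C(C(=O)OC)[C@H]2C[C@@H]1O3 | intermediate
5 | seco alkynyl alcohol ester | C#C[C@H]1[C@H](O[Si](C)(C)C(C)(C)C)OC=C(C(=O)OC)[C@H]1CCO | intermediate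
6 | seco alkynyl alcohol acid | C#C[C@H]1[C@H](O[Si](C)(C)C(C)(C)C)OC=C(C(O)=O)[C@H]1CCO | intermediate
7 | C4 vinyl iodide alcohol | C#C[C@H]1[C@H](O[Si](C)(C)C(C)(C)C)OC=C(I)[C@H]1CCO | intermediate
8 | diiodide silyl acetal | C#C[C@H]1[C@H](O[Si](C)(C)C(C)(C)C)OC=C(I)[C@H]1CCI | intermediate
9 | diiodide lactol | C#C[C@H]1[C@H](O)OC=C(I)[C@H]1CCI | intermediate
10 | diiodide C1 acetate (OAc cis to ethynyl) | C#C[C@H]1[C@@H](OC(C)=O)OC=C(I)[C@H]1CCI | intermediate
11 | (S)‑glyceraldehyde acetonide | O=C[C@@H]1COC(C)(C)O1 | starting material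
12 | (R)‑2,2‑dimethyl‑4‑(2‑methylprop‑1‑enyl)‑1,3‑dioxolane | CC(C)=C[C@@H]1COC(C)(C)O1 | intermediate
13 | (R)‑4‑methylpent‑3‑ene‑1,2‑diol | CC(C)=C[C@@H](O)CO | intermediate
14 | (R)‑4‑methyl‑1‑(triethylsilyloxy)pent‑3‑en‑2‑yl benzoate | CC(C)=C[C@@H](OC(=O)c1ccccc1)CO[Si](CC)(CC)CC | intermediate
15 | (R)‑2‑(benzoyloxy)‑4‑methylpent‑3‑enal | CC(C)=C[C@@H](OC(=O)c1ccccc1)C=O | intermediate
16 | NHK adduct (12S‑OH, 13R‑OBz) | C#C[C@H]1[C@@H](OC(C)=O)OC=C([C@H](O)[C@@H](C=C(C)C)OC(=O)c2ccccc2)[C@H]1CCI | intermediate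
17 | C12 acetate alkyl iodide | C#C[C@H]1[C@@H](OC(C)=O)OC=C([C@H](OC(C)=O)[C@@H](C=C(C)C)OC(=O)c2ccccc2)[C@H]1CCI | intermediate
18 | (R)‑glyceraldehyde acetonide | O=C[C@H]1COC(C)(C)O1 | starting material
19 | (S)‑4‑(2,2‑dibromovinyl)‑2,2‑dimethyl‑1,3‑dioxolane | BrC(Br)=C[C@H]1COC(C)(C)O1 | intermediate
20 | (S)‑2,2‑dimethyl‑4‑(prop‑1‑ynyl)‑1,3‑dioxolane | CC#C[C@H]1COC(C)(C)O1 | intermediate
21 | (S,E)‑4‑(2‑iodoprop‑1‑enyl)‑2,2‑dimethyl‑1,3‑dioxolane | I/C(C)=C/[C@H]1COC(C)(C)O1 | intermediate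
22 | (S,E)‑4‑iodopent‑3‑ene‑1,2‑diol | I/C(C)=C/[C@H](O)CO | intermediate
23 | (S,E)‑4‑iodo‑1‑(triethylsilyloxy)pent‑3‑en‑2‑yl acetate | I/C(C)=C/[C@H](OC(C)=O)CO[Si](CC)(CC)CC | intermediate
24 | Negishi product (C10–OTES) | C#C[C@H]1[C@@H](OC(C)=O)OC=C([C@H](OC(C)=O)[C@@H](C=C(C)C)OC(=O)c2ccccc2)[C@H]1CC/C(C)=C/[C@H](OC(C)=O)CO[Si](CC)(CC)CC | intermediate
25 | ynal | C#C[C@H]1[C@@H](OC(C)=O)OC=C([C@H](OC(C)=O)[C@@H](C=C(C)C)OC(=O)c2ccccc2)[C@H]1CC/C(C)=C/[C@H](OC(C)=O)C=O | intermediate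
26 | target | C=C1[C@H]2[C@@H](OC(C)=O)OC=C([C@H](OC(C)=O)[C@@H](C=C(C)C)OC(=O)c3ccccc3)[C@H]2CC/C(C)=C/[C@H](OC(C)=O)[C@H]1O | target

## Step count

Total: 23 steps. Longest linear sequence: 14 steps from genipin (steps 1–9, 14, 15, 21, 22, 23).

## Three steps most likely to fail

1. **Step 23 (proposed new electroreductive ynal macrocyclization).** Risks: Ni(0) ionising the allylic esters, cathodic loss of the α‑acetoxy group, endo cyclization, and the wrong C10 epimer. Fallback with known chemistry: convert the alkyne of 24 into the 2‑iodo‑1‑alkene (Mo‑catalysed α‑selective hydrostannation, then I2), oxidise as in step 22, and close the ring by a stoichiometric CrCl2/cat. NiCl2 Nozaki–Hiyama–Kishi macrocyclization. If the 9,10‑cis alcohol forms, correct C10 by Dess–Martin oxidation to the enone and Luche reduction.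

2. **Step 14 (NHK at the β‑iodo enol ether).** Risks: ring‑opening of the alkenyl‑chromium by β‑alkoxide elimination, and benzoate migration in the product. Fallback: stannylate 10 (Me6Sn2, Pd) and run a Pd/Cu Stille acylation with the acid chloride of (R)‑2‑(PMB‑oxy)‑4‑methylpent‑3‑enoic acid to give the C12 ketone. Then apply Zn(BH4)2 chelation‑controlled reduction (anti), acetylation, DDQ and benzoylation.

3. **Step 9 (anomeric Mitsunobu).** Risks: SN1 leakage or reaction through the minor lactol anomer, giving the wrong C1 epimer; lactol 9 is also labile. Fallback: oxidise lactol 9 to the δ‑lactone (TPAP/NMO) and use DIBAL‑H reduction with in situ Ac2O/DMAP/pyridine trapping (reductive acetylation). Hydride adds anti to the C11a substituent, which places OAc cis to it.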